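# Design of a total synthesis of CNP0450810.8 (compound 29)

## The problem

Compound 29 is a cis-fused octalin. Atoms keep the decalin numbers of the target throughout (ring A = C1–C4, C4a, C8a with the C3=C4 double bond; ring B = C4a, C5–C8, C8a); α is the face of ring B that carries H4a and H8a, β the other face. Six stereocentres (C1, C2, C8a, C4a, C8, C7) form one unbroken chain: the pentadienoic acid at C1 is α, the (E)-but-2-en-2-yl group at C2 is β, and the C8 methyl group and the C7 sulfate are both β. C4a and C8a cannot be corrected once the rings are joined, so the ring-forming step must deliver the cis fusion. The only centre that can be set early and then steer the others is C1: on a monocyclic ring-A precursor it can direct C2 (trans) and the face on which ring B is attached, while C8 must come from the geometry of the incoming fragment and C7 from the shape of the finished bicycle. Several features forbid rough treatment: the C2–H bond is doubly allylic (skipped diene of C3=C4 and the butenyl group), the dienoic acid is a Michael acceptor, and the secondary sulfate monoester is polar and acid-labile and belongs at the very end. Any C7 ketone makes C8 epimerisable, and because the 8β-methyl group stands in a peri relationship to the C1 substituent the natural configuration cannot be assumed to be the thermodynamic one; likewise a C4 carbonyl makes C4a epimerisable towards the trans-decalin. The feature that opens the synthesis is the pattern on ring B: H4a, H8a, H8 and H7 all lie on the α face and the C7 oxygen is 1,4 to C4a. With a carbonyl group placed at C4, this is the imprint of an endo Diels–Alder reaction between a 2-silyloxypenta-1,3-diene (C5–C8 with the C8 methyl group) and a ring-A enone (C4 ketone, C4a=C8a alkene), and the same carbonyl is later the handle for the C3=C4 double bond.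

## Retrosynthesis

**29 ⇒ 25 (via 28 and 27).** The O–S bond at C7 and the acyl C–O bond of the acid are cut last. A sulfate monoester cannot be chromatographed on silica and does not tolerate acid, so carrying it (or a protected form) through earlier steps is inferior to sulfating the neutral hydroxy ester 25. The forward steps must sulfate a hindered secondary alcohol without touching the dienoate (25 → 27) and then cleave the ethyl ester with hydroxide, which a sulfate monoester anion resists (27 → 28 → 29).

**25 ⇒ 22 + 23.** The double bond next to C1 in the side chain is cut, which removes four carbons and both E-alkenes in one vinylogous Horner–Wadsworth–Emmons step. Two successive two-carbon olefinations would cost three extra steps; a cross-coupling would first require homologation of C1. The precursors are aldehyde 22 and the commercial phosphonate 23. The forward reaction must be E-selective, must not epimerise C1 and must tolerate the free C7 hydroxyl, which is left unprotected on purpose. Aldehyde 22 comes from diol 21 by an oxidation that distinguishes primary from hindered secondary hydroxyl.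

**21 ⇒ 20 ⇒ 19.** The C7–H bond (hydride) and the two O–Si bonds are cut. Diol 21 comes from keto alcohol 20 by hydride delivery to the α face, and 20 from bis-silyl compound 19 by one desilylation. The C7 oxygen is thus carried as a silyl enol ether from the cycloaddition onward, so the two ring carbonyls never have to be told apart. The demands are a non-basic unmasking (C8 must not equilibrate) and α-face reduction.

**19 ⇒ 17 ⇒ 16.** The C3=C4 double bond is traced to the C4 carbonyl of 16 through carbinol 17. The neighbouring option, regioselective enol triflate formation and reduction, asks a base to distinguish two methine α-positions; the reduction–syn-elimination pair instead reads regiochemistry from stereochemistry, because after α-face reduction the 4β-hydroxyl is cis only to H3. The forward steps must reduce C4 from the convex face without epimerising C4a and must dehydrate without ionisation.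

**16 ⇒ 13 + 15 (key disconnection).** The C4a–C5 and C8–C8a bonds are cut. This is the only cut that removes ring B and three stereocentres (C4a, C8a, C8) at once while leaving the controlling C1 centre on a monocycle. The cuts that open ring A instead each require a stereodefined bridged or open-chain precursor of comparable complexity to the target (see below). The precursors are enone 13, with three contiguous all-trans centres, and the achiral diene 15. The forward reaction must place the oxygen para to C4a, be endo, attack the face anti to the C1 group against the opposing pull of the C2 butenyl group, and keep the silyl enol ether intact.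

**15 ⇒ 14.** The O–Si bond is cut; diene 15 is the silyl dienol ether of the commercial vinyl ketone 14. The (Z)-isomer, with the methyl group on the outside of the s-cis diene, is the thermodynamic product and the only one that reacts.

**13 ⇒ 10 ⇒ 5 + 6.** The C4a=C8a double bond is traced to ketone 10 (regiochemistry from the kinetic enolate at the CH2 group). The C2–butenyl and C3–methyl bonds are then cut together as a conjugate addition–enolate alkylation on enone 5, with alkenyl bromide 6 as the source of the (E)-butenyl group. Both new centres follow from C1 by the trans rule on a simple cyclohexenone, which is more reliable than installing them on the bicycle.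

**5 ⇒ 4 ⇒ 2 ⇒ 1.** Enone 5 is reached by Saegusa oxidation of enol silane 4, which comes from desymmetrisation of the prochiral ketone 2 (enantioselective removal of one of two enantiotopic α-hydrogens), itself the silyl ether of commercial keto alcohol 1. The single stereocentre from which all others derive is thus set in one step from an achiral ring.

## Roads not taken

**Alternative 1:** Ring B would be closed by an anionic oxy-Cope rearrangement.
- *Cut:* the C4a–C5 bond, with the C3–C7 bond re-formed in the backward sense. This leads to the bicyclo[2.2.2]octenol A1 (bridgeheads C3 and C8a; bridges C4=C4a, C1–C2 and C7–C8; tertiary carbinol at C7 with its vinyl group on the side of the alkene bridge).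
- *Forward key step:* KH and 18-crown-6 deprotonate A1; the [3,3] shift forms C4a–C5, breaks C3–C7 and, after protonation at C6, gives ketone A2, which is the silyl ether of 20.
- *Merits:* the cis fusion is a geometric necessity, the C3=C4 double bond is created directly, and the C7 ketone appears without a masking group. In these respects it is better than the chosen plan, which spends two steps (8 and 9) on the alkene and carries a facial-selectivity risk.
- *Weak points:* A1 has a quaternary bridgehead, five further stereocentres and a tertiary vinyl carbinol. Its own assembly needs a cycloaddition of a trisubstituted cyclohexadiene with a ketene equivalent whose regio- and facial control is no easier than the problem it replaces, and a new source of absolute configuration. The rearrangement runs under strongly basic conditions in which the product enolate can equilibrate C8 (crowded by C1) and in which the doubly allylic C2–H is exposed.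
- *Comparison:* the chosen plan offers a five-step access to 13 from a symmetric ketone, absolute configuration from one desymmetrisation, and non-basic conditions whenever the C7 ketone exists.

**Alternative 2:** Ring A would be closed by an intramolecular Michael addition under enamine catalysis.
- *Cut:* the C1–C8a bond, leading to keto aldehyde A3, a 4-substituted 2-methylcyclohex-2-enone (C7 ketone, C8=C8a) whose C4a side chain is (Z)-CH=C(Me)–CH(butenyl)–CH2–CHO.
- *Forward key step:* pyrrolidine and benzoic acid activate the aldehyde of A3 by enamine catalysis; C1 adds to C8a in a 6-exo closure to give keto aldehyde A4.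
- *Merits:* mild and metal-free; the tether from C4a forces the cis fusion; C3=C4 is already present; the C1 formyl group is ready for olefination, which saves the desilylation and oxidation of the chosen route.
- *Weak points:* A3 needs a (Z)-trisubstituted alkene flanked by two stereocentres (C2, C4a) on an enantiopure enone, a long open-chain exercise. C1 and C8 would be set by equilibration, and the 8β-methyl group is cis to C1 in a peri contact, so the thermodynamic sink may be the wrong C8 epimer. A4 is a 1,5-keto aldehyde open to aldol closure between C6 and the formyl carbon under the same amine–acid conditions. The C2–H of A3 can slip into conjugation.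
- *Comparison:* the chosen plan sets C8 kinetically by the endo rule and never equilibrates it.

**Alternative 3:** Ring A would be closed by an intramolecular Heck reaction.
- *Cut:* the C4–C4a bond, leading to (Z)-alkenyl iodide A5 (ring B as a cyclohexene with C4a=C5, 7β-silyloxy, 8β-methyl; C8a bearing CH(CO2Me)–CH(butenyl)–C(Me)=CHI).
- *Forward key step:* Pd(OAc)2, PPh3 and Ag2CO3; oxidative addition of the C–I bond of A5 to zerovalent palladium, 6-exo carbopalladation of C4a=C5 and β-hydride elimination towards C6 give diene ester A6.
- *Merits:* the closure is reliable, the tether enforces the cis fusion, the C3=C4 alkene comes directly from the alkenyl iodide, and C7 and C8 are fixed on ring B beforehand, so no late hydride selectivity is needed. On these points it is at least as good as the chosen plan.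
- *Weak points:* five stereocentres (C1, C2, C7, C8, C8a) and a Z-trisubstituted alkenyl iodide must be in place before the ring closes. A6 carries a C5=C6 alkene that has to be hydrogenated selectively beside two trisubstituted alkenes, and an ester at C1 that needs a redox adjustment, so the sequence after ring closure is longer.
- *Comparison:* the chosen plan forms two bonds and three stereocentres in one step from a monocycle made in five steps. Its price is the facial contest in step 7 and the two-step removal of the C4 carbonyl.

Key step: step 7

Assumption on the chemistry: the sense of the enantioselective deprotonation in step 2 is taken from 4-tert-butylcyclohexanone, for which the (R,R)-amide gives the (S)-enol silane; should ketone 2 respond in the opposite sense, the (S,S)-amide is used.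
Remark: the target is written in its fully protonated form and step 15 is written to deliver that form; the disodium salt 28 is the form to store.

## Route

Step 1
Reactants: 1 4-(hydroxymethyl)cyclohexan-1-one
Product: 2 4-{[(tert-butyldimethylsilyl)oxy]methyl}cyclohexan-1-one
Conditions: TBSCl, imidazole, CH2Cl2, 0 °C → rt
Reagents that add atoms: tert-butyldimethylsilyl chloride, CC(C)(C)[Si](C)(C)Cl
Why: Silylation of a primary alcohol with a silyl chloride and imidazole; the ketone is untouched, and the TBS ether tolerates the amide bases, the cuprate and the Lewis acid that follow.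

Step 2
Reactants: 2 4-{[(tert-butyldimethylsilyl)oxy]methyl}cyclohexan-1-one
Product: 4 {[(4S)-4-{[(tert-butyldimethylsilyl)oxy]methyl}cyclohex-1-en-1-yl]oxy}trimethylsilane, via lithium enolate 3 (not isolated)
Conditions: LiN[(R)-CH(Me)Ph]2 (from the amine and n-BuLi), LiCl, Me3SiCl present from the start, THF, −78 °C
Reagents that add atoms: chlorotrimethylsilane, C[Si](C)(C)Cl
Why: Enantioselective deprotonation of a prochiral 4-substituted cyclohexanone by a C2-symmetric chiral lithium amide with in situ silyl trapping; the base distinguishes the two enantiotopic axial α-hydrogens of the chair with equatorial side chain, so the C1 stereocentre (S in 4) arises by desymmetrisation.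

Step 3
Reactants: 4 {[(4S)-4-{[(tert-butyldimethylsilyl)oxy]methyl}cyclohex-1-en-1-yl]oxy}trimethylsilane
Product: 5 (4S)-4-{[(tert-butyldimethylsilyl)oxy]methyl}cyclohex-2-en-1-one
Conditions: Pd(OAc)2 (10 mol %), O2 (1 atm), DMSO, rt
Reagents that add atoms: none
Why: Saegusa oxidation: the enol silane gives a divalent palladium enolate, β-hydride elimination releases the enone and O2 reoxidises the metal; the double bond appears on the side fixed in step 2 (C2=C3, next to C1), so the stereocentre is untouched.

Step 4
Reactants: 5 (4S)-4-{[(tert-butyldimethylsilyl)oxy]methyl}cyclohex-2-en-1-one; 6 (E)-2-bromobut-2-ene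
Product: 10 (2S,3R,4S)-3-[(E)-but-2-en-2-yl]-4-{[(tert-butyldimethylsilyl)oxy]methyl}-2-methylcyclohexan-1-one, via alkenyllithium 7 (not isolated), via dialkenylcuprate 8 (not isolated), via lithium enolate 9 (not isolated)
Conditions: 6, t-BuLi (2 equiv), Et2O, −78 °C; CuI (0.5 equiv per Li), −40 °C; 5, −78 → −40 °C; MeI, HMPA, −40 → 0 °C; aq NH4Cl
Reagents that add atoms: iodomethane, CI
Why: Bromine–lithium exchange keeps the alkene geometry; conjugate addition of the dialkenylcuprate to the 4-substituted cyclohexenone occurs anti to the C1 group (butenyl β at C2), and the regiodefined enolate 9 is methylated at C3 anti to the new butenyl group (tandem conjugate addition–enolate alkylation), which gives the all-trans, all-equatorial ketone.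

Step 5
Reactants: 10 (2S,3R,4S)-3-[(E)-but-2-en-2-yl]-4-{[(tert-butyldimethylsilyl)oxy]methyl}-2-methylcyclohexan-1-one
Product: 13 (4S,5R,6S)-5-[(E)-but-2-en-2-yl]-4-{[(tert-butyldimethylsilyl)oxy]methyl}-6-methylcyclohex-2-en-1-one, via kinetic lithium enolate 11 (not isolated), via sulfilimine adduct 12 (not isolated)
Conditions: LiN(i-Pr)2, THF, −78 °C; PhS(Cl)=N-t-Bu, −78 °C
Reagents that add atoms: none
Why: The hindered amide removes a proton from the CH2 group (C4a) and not from the methine C3; the enolate attacks sulfur of the sulfinimidoyl chloride and adduct 12 undergoes syn-elimination at low temperature (one-pot ketone dehydrogenation), so the C4a=C8a enone forms with C1–C3 unchanged.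

Step 6
Reactants: 14 pent-1-en-3-one
Product: 15 tert-butyl(dimethyl){[(3Z)-penta-1,3-dien-3-yl]oxy}silane
Conditions: TBSOTf, Et3N, Et2O, 0 °C
Reagents that add atoms: tert-butyldimethylsilyl trifluoromethanesulfonate, CC(C)(C)[Si](C)(C)OS(=O)(=O)C(F)(F)F
Why: Soft enolisation of the ethyl ketone with silyl triflate and amine gives the cross-conjugated silyl dienol ether, the favoured (Z)-isomer having its methyl group trans to the vinyl group (outside position of the s-cis diene); a TBS group is chosen so that the enol ether outlasts hydride reduction, chromatography and the dehydration.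

Step 7
Reactants: 13 (4S,5R,6S)-5-[(E)-but-2-en-2-yl]-4-{[(tert-butyldimethylsilyl)oxy]methyl}-6-methylcyclohex-2-en-1-one; 15 tert-butyl(dimethyl){[(3Z)-penta-1,3-dien-3-yl]oxy}silane
Product: 16 cis-fused adduct: C4 ketone, C6=C7 tert-butyldimethylsilyl enol ether, 1α-{[(tert-butyldimethylsilyl)oxy]methyl}, 2β-[(E)-but-2-en-2-yl], 3α-methyl, 8β-methyl, H4a and H8a α
Conditions: Me2AlCl (1.2 equiv), 15 (3 equiv), CH2Cl2, −78 → −30 °C; Et3N, then aq NaHCO3
Reagents that add atoms: none
Why: Me2AlCl binds the C4 carbonyl oxygen and lowers the enone LUMO; the most nucleophilic diene terminus, the enol-ether β-carbon C8, bonds to the β-carbon C8a and C5 bonds to C4a in a concerted, strongly asynchronous [4+2] cycloaddition. The closest known reaction type is the Lewis-acid-promoted Diels–Alder reaction of 2-silyloxy-1,3-dienes with cyclohex-2-enones, which gives cis-fused decalones with the silyloxy group para to the acyl-bearing carbon. Ring B is closed by intermolecular [4+2] annulation, both σ-bonds forming on the same face of the enone, so C4a and C8a are set together and the fusion is cis by necessity. Regiochemistry follows from the silyloxy donor outweighing the terminal methyl group, which places the C7 oxygen 1,4 to C4a. The diene should add to the β face, anti to the pseudo-equatorial C1 silyloxymethyl group, which lies directly beside C8a and would clash with the methyl-bearing diene terminus on the α face; this fixes the absolute configuration of C8a and C4a. The endo orientation (ring A and the complexed carbonyl under the diene) places the outside methyl group of the (Z)-dienol ether cis to the C8a–C1 bond, which gives 8β-methyl with H8 on the α face. The selectivity most at stake is facial, since the β-oriented C2 butenyl group on its own would favour α attack; the adjacency of C1 to the bond being formed and the methyl group on the bonding terminus are counted on to decide it, and low temperature with an amine quench keeps C4a and the silyl enol ether intact.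

Step 8
Reactants: 16 cis-fused adduct (C4 ketone, C6=C7 silyl enol ether)
Product: 17 4β-carbinol: as 16 with C4 bearing a β-hydroxyl group (H4 α)
Conditions: LiAlH4, Et2O, −78 °C; aq NaOH work-up
Reagents that add atoms: none
Why: In the cis-decalone the C4a–C5 bond is axial on ring A and ring B covers the β face of the carbonyl, so the small hydride attacks along the axial trajectory from the convex α face and gives the equatorial 4β-alcohol (diastereoselective ketone reduction); at −78 °C reduction outruns enolisation, so C3 and C4a keep their configuration.

Step 9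
Reactants: 17 4β-carbinol
Product: 19 diene: C3=C4 alkene, C6=C7 tert-butyldimethylsilyl enol ether, 1α-{[(tert-butyldimethylsilyl)oxy]methyl}, 2β-[(E)-but-2-en-2-yl], 3-methyl, 8β-methyl, H4a and H8a α, via sulfamate salt 18 (not isolated)
Conditions: MeO2CN(−)SO2N(+)Et3 (Burgess reagent), toluene, 60 °C
Reagents that add atoms: none
Why: The alcohol is converted into sulfamate 18, which fragments by a cyclic syn-elimination (Burgess dehydration); only H3 is cis to the C4 oxygen, H4a being trans, so the C3=C4 alkene should form alone and the C3 stereocentre is consumed.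

Step 10
Reactants: 19 diene with C6=C7 silyl enol ether
Product: 20 keto alcohol: C7 ketone, C3=C4 alkene, 1α-hydroxymethyl, 2β-[(E)-but-2-en-2-yl], 3-methyl, 8β-methyl, H4a and H8a α
Conditions: HF·pyridine, pyridine, THF, 0 °C → rt
Reagents that add atoms: none
Why: Buffered fluoride cleaves the silyl enol ether (protonation at C6 gives the C7 ketone) and the primary silyl ether in one operation; the medium is not basic, so the epimerisable C8 centre and the doubly allylic C2–H are left alone.

Step 11
Reactants: 20 keto alcohol
Product: 21 diol: 7β-hydroxyl (H7 α), 1α-hydroxymethyl, otherwise as 20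
Conditions: LiBH(s-Bu)3 (3 equiv), THF, −78 °C; H2O
Reagents that add atoms: none
Why: Bulky trialkylborohydride reduction; the β face of the C7 carbonyl is shielded by ring A (C1 is axial on ring B, 1,3 to C7) and by the adjacent 8β-methyl group, so hydride enters from the α face and gives the 7β-alcohol cis to the C8 methyl group; one equivalent of hydride is consumed by the primary hydroxyl.

Step 12
Reactants: 21 diol
Product: 22 hydroxy aldehyde: 1α-formyl, 7β-hydroxyl, otherwise as 21
Conditions: TEMPO (10 mol %), PhI(OAc)2, CH2Cl2, rt
Reagents that add atoms: none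
Why: Oxoammonium-mediated oxidation is selective for a primary over a hindered secondary alcohol and stops at the aldehyde in anhydrous medium; the neutral conditions preserve C1.

Step 13
Reactants: 22 hydroxy aldehyde; 23 ethyl (2E)-4-(diethoxyphosphoryl)but-2-enoate
Product: 25 ethyl (2E,4E)-5-[1α-yl of the 7β-hydroxy octalin]penta-2,4-dienoate: as 22 with CH=CH–CH=CH–CO2Et in place of the formyl group, via lithiated phosphonate 24 (not isolated)
Conditions: 23, LiN(SiMe3)2 (slightly less than 1 equiv per 23), THF, −78 °C; 22, −78 → 0 °C
Reagents that add atoms: none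
Why: Vinylogous Horner–Wadsworth–Emmons olefination; the allylic phosphonate anion reacts at the carbon α to phosphorus with the aldehyde and the stabilised anion gives the (2E,4E)-dienoate; with no excess amide present the anion is too weak a base to remove the C1–H or to be quenched by the C7 hydroxyl.

Step 14
Reactants: 25 hydroxy dienoate
Product: 27 sodium salt of the 7β-sulfate monoester of 25, via pyridinium sulfate 26 (not isolated)
Conditions: SO3·pyridine, pyridine, 40 °C; aq NaHCO3
Reagents that add atoms: sulfur trioxide–pyridine complex, [O-]S(=O)(=O)[n+]1ccccc1; sodium hydrogencarbonate, [Na+].OC([O-])=O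
Why: O-Sulfonation of the secondary alcohol by the SO3–amine complex gives the pyridinium sulfate monoester, exchanged to the sodium salt on bicarbonate work-up; the C7–O bond is not broken, so the configuration is retained, and ester and polyene are inert.

Step 15
Reactants: 27 sodium sulfate ester
Product: 29 (2E,4E)-5-[(1S,2S,4aS,7R,8S,8aR)-2-[(2E)-but-2-en-2-yl]-3,8-dimethyl-7-(sulfooxy)-1,2,4a,5,6,7,8,8a-octahydronaphthalen-1-yl]penta-2,4-dienoic acid (target), via disodium salt 28 (not isolated)
Conditions: NaOH, THF/MeOH/H2O, rt; HCl (aq) to pH 2, 0 °C, cold extraction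
Reagents that add atoms: sodium hydroxide, [Na+].[OH-]
Why: Saponification of the dienoate by acyl substitution; a sulfate monoester anion resists hydroxide at room temperature, so only the ethyl ester is cleaved, and brief cold acidification gives the protonated form before the sulfate can hydrolyse.

## Compound list

1 | 4-(hydroxymethyl)cyclohexan-1-one | O=C1CCC(CO)CC1 | starting material
2 | 4-{[(tert-butyldimethylsilyl)oxy]methyl}cyclohexan-1-one | O=C1CCC(CO[Si](C)(C)C(C)(C)C)CC1 | intermediate
3 | lithium (4S)-4-{[(tert-butyldimethylsilyl)oxy]methyl}cyclohex-1-en-1-olate (formed and silylated in the flask) | [Li+].[O-]C1=CC[C@@H](CO[Si](C)(C)C(C)(C)C)CC1 | intermediate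
4 | {[(4S)-4-{[(tert-butyldimethylsilyl)oxy]methyl}cyclohex-1-en-1-yl]oxy}trimethylsilane | C[Si](C)(C)OC1=CC[C@@H](CO[Si](C)(C)C(C)(C)C)CC1 | intermediate
5 | (4S)-4-{[(tert-butyldimethylsilyl)oxy]methyl}cyclohex-2-en-1-one | O=C1C=C[C@@H](CO[Si](C)(C)C(C)(C)C)CC1 | intermediate
6 | (E)-2-bromobut-2-ene | C/C=C(\C)Br | starting material
7 | (Z)-but-2-en-2-yllithium (methyl groups cis, geometry of 6 retained; formed in the flask) | C/C=C(\C)[Li] | intermediate
8 | lithium bis[(E)-but-2-en-2-yl]cuprate, LiCu(C4H7)2 (formed in the flask) | [Li+].C/C=C(\C)[Cu-]C(/C)=C/C | intermediate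
9 | lithium (3R,4S)-3-[(E)-but-2-en-2-yl]-4-{[(tert-butyldimethylsilyl)oxy]methyl}cyclohex-1-en-1-olate (formed in the flask) | [Li+].C/C=C(\C)[C@H]1C=C([O-])CC[C@@H]1CO[Si](C)(C)C(C)(C)C | intermediate
10 | (2S,3R,4S)-3-[(E)-but-2-en-2-yl]-4-{[(tert-butyldimethylsilyl)oxy]methyl}-2-methylcyclohexan-1-one | C/C=C(\C)[C@H]1[C@H](C)C(=O)CC[C@@H]1CO[Si](C)(C)C(C)(C)C | intermediate
11 | lithium (4S,5R,6S)-5-[(E)-but-2-en-2-yl]-4-{[(tert-butyldimethylsilyl)oxy]methyl}-6-methylcyclohex-1-en-1-olate (kinetic enolate, formed in the flask) | [Li+].C/C=C(\C)[C@H]1[C@H](C)C([O-])=CC[C@@H]1CO[Si](C)(C)C(C)(C)C | intermediate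
12 | (2S,3R,4S)-3-[(E)-but-2-en-2-yl]-6-(N-tert-butyl-S-phenylsulfinimidoyl)-4-{[(tert-butyldimethylsilyl)oxy]methyl}-2-methylcyclohexan-1-one (new carbon and sulfur centres unassigned; formed in the flask) | C/C=C(\C)[C@H]1[C@H](C)C(=O)C(S(=NC(C)(C)C)c2ccccc2)C[C@@H]1CO[Si](C)(C)C(C)(C)C | intermediate
13 | (4S,5R,6S)-5-[(E)-but-2-en-2-yl]-4-{[(tert-butyldimethylsilyl)oxy]methyl}-6-methylcyclohex-2-en-1-one | C/C=C(\C)[C@H]1[C@H](C)C(=O)C=C[C@@H]1CO[Si](C)(C)C(C)(C)C | intermediate
14 | pent-1-en-3-one | CCC(=O)C=C | starting material
15 | tert-butyl(dimethyl){[(3Z)-penta-1,3-dien-3-yl]oxy}silane | C=C/C(O[Si](C)(C)C(C)(C)C)=C/C | intermediate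
16 | cis-fused adduct: C4 ketone, C6=C7 TBS enol ether, 1α-CH2OTBS, 2β-(E)-but-2-en-2-yl, 3α-methyl, 8β-methyl, H4a and H8a α | C/C=C(\C)[C@H]1[C@H](C)C(=O)[C@H]2CC=C(O[Si](C)(C)C(C)(C)C)[C@@H](C)[C@H]2[C@@H]1CO[Si](C)(C)C(C)(C)C | intermediate
17 | 4β-carbinol of 16 (H4 α) | C/C=C(\C)[C@H]1[C@H](C)[C@@H](O)[C@H]2CC=C(O[Si](C)(C)C(C)(C)C)[C@@H](C)[C@H]2[C@@H]1CO[Si](C)(C)C(C)(C)C | intermediate
18 | triethylammonium salt of the 4β-O-[N-(methoxycarbonyl)sulfamate] of 17 (formed in the flask) | CC[NH+](CC)CC.C/C=C(\C)[C@H]1[C@H](C)[C@@H](OS(=O)(=O)[N-]C(=O)OC)[C@H]2CC=C(O[Si](C)(C)C(C)(C)C)[C@@H](C)[C@H]2[C@@H]1CO[Si](C)(C)C(C)(C)C | intermediate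
19 | cis-fused diene: C3=C4 alkene, C6=C7 TBS enol ether, 1α-CH2OTBS, 2β-(E)-but-2-en-2-yl, 3-methyl, 8β-methyl | C/C=C(\C)[C@H]1C(C)=C[C@H]2CC=C(O[Si](C)(C)C(C)(C)C)[C@@H](C)[C@H]2[C@@H]1CO[Si](C)(C)C(C)(C)C | intermediate
20 | keto alcohol: C7 ketone, C3=C4 alkene, 1α-CH2OH, 2β-(E)-but-2-en-2-yl, 3-methyl, 8β-methyl | C/C=C(\C)[C@H]1C(C)=C[C@H]2CCC(=O)[C@@H](C)[C@H]2[C@@H]1CO | intermediate
21 | diol: 7β-OH, 1α-CH2OH, otherwise as 20 | C/C=C(\C)[C@H]1C(C)=C[C@H]2CC[C@@H](O)[C@@H](C)[C@H]2[C@@H]1CO | intermediate
22 | hydroxy aldehyde: 7β-OH, 1α-CHO | C/C=C(\C)[C@H]1C(C)=C[C@H]2CC[C@@H](O)[C@@H](C)[C@H]2[C@@H]1C=O | intermediate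
23 | ethyl (2E)-4-(diethoxyphosphoryl)but-2-enoate | CCOC(=O)/C=C/CP(=O)(OCC)OCC | starting material
24 | lithium salt of 23, carbanion α to phosphorus (formed in the flask) | [Li+].CCOC(=O)/C=C/[CH-]P(=O)(OCC)OCC | intermediate
25 | ethyl (2E,4E)-dienoate with free 7β-OH | C/C=C(\C)[C@H]1C(C)=C[C@H]2CC[C@@H](O)[C@@H](C)[C@H]2[C@@H]1/C=C/C=C/C(=O)OCC | intermediate
26 | pyridinium salt of the 7β-sulfate monoester of 25 (formed in the flask) | C/C=C(\C)[C@H]1C(C)=C[C@H]2CC[C@@H](OS(=O)(=O)[O-])[C@@H](C)[C@H]2[C@@H]1/C=C/C=C/C(=O)OCC.c1cc[nH+]cc1 | intermediate
27 | sodium salt of the 7β-sulfate monoester of 25 | C/C=C(\C)[C@H]1C(C)=C[C@H]2CC[C@@H](OS(=O)(=O)[O-])[C@@H](C)[C@H]2[C@@H]1/C=C/C=C/C(=O)OCC.[Na+] | intermediate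
28 | disodium salt of 29 (carboxylate and sulfate; formed in the flask) | C/C=C(\C)[C@H]1C(C)=C[C@H]2CC[C@@H](OS(=O)(=O)[O-])[C@@H](C)[C@H]2[C@@H]1/C=C/C=C/C(=O)[O-].[Na+].[Na+] | intermediate
29 | (2E,4E)-5-[(1S,2S,4aS,7R,8S,8aR)-2-[(2E)-but-2-en-2-yl]-3,8-dimethyl-7-(sulfooxy)-1,2,4a,5,6,7,8,8a-octahydronaphthalen-1-yl]penta-2,4-dienoic acid (CNP0450810.8) | C/C=C(\C)[C@H]1C(C)=C[C@H]2CC[C@@H](OS(=O)(=O)O)[C@@H](C)[C@H]2[C@@H]1/C=C/C=C/C(=O)O | target

## Step count and weak points

Total: 15 steps. Longest linear sequence: 14 steps (steps 1–5 and 7–15); step 6 is a one-step branch. The enantiomeric purity fixed in step 2 is carried to the end; a crystalline later intermediate would be the place to raise it if required.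

**Step 7 (key step).** The most likely failure is poor facial selectivity. A chair-like approach of the diene to the α face, anti to the C2 butenyl group, competes with the wanted β-face approach anti to the C1 group, and a stepwise Michael-type pathway could also erode endo control at C8.
Fallback (sets out from 2, returns at 16): the cycloaddition is moved in front of the C2 and C3 substituents, so that C1 is the only control element and acts unopposed.
- Ketone 2 is deprotonated with the (S,S)-amide in the presence of Me3SiCl to give {[(4R)-4-{[(tert-butyldimethylsilyl)oxy]methyl}cyclohex-1-en-1-yl]oxy}trimethylsilane F1.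
- Saegusa oxidation gives (4R)-4-{[(tert-butyldimethylsilyl)oxy]methyl}cyclohex-2-en-1-one F2, in which the alkene lies between C4a and C8a and C2 and C3 are still CH2 groups.
- Me2AlCl-promoted cycloaddition of F2 with 15 gives the cis-fused adduct without C2 and C3 substituents F3.
- Kinetic deprotonation of F3 at the CH2 group C3 (not at the ring-fusion methine C4a) with LiN(i-Pr)2, followed by PhS(Cl)=N-t-Bu, gives the C2=C3 enone F4.
- Addition of cuprate 8 to F4 anti to the C1 group, with methylation of the enolate at C3, rejoins the route at 16.
The number of steps is unchanged.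

**Step 4.** The most likely failure is slow alkylation of the copper-containing enolate, with proton exchange between enolate and product leading to over-methylation or methylation at C4a.
Fallback (sets out from 5, returns at 10): the methyl group is installed before the conjugate addition.
- Enone 5 is iodinated at the α-carbon (I2, pyridine) to give (4S)-4-{[(tert-butyldimethylsilyl)oxy]methyl}-2-iodocyclohex-2-en-1-one F5.
- Suzuki coupling (MeB(OH)2, Pd(PPh3)4, K3PO4) gives (4S)-4-{[(tert-butyldimethylsilyl)oxy]methyl}-2-methylcyclohex-2-en-1-one F6.
- Addition of cuprate 8 to F6 anti to the C1 group, protonation, and equilibration of C3 with NaOMe in MeOH to the all-equatorial isomer gives 10.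

**Step 8.** The most likely failure is hydride delivery from the β face, or partial epimerisation of C4a before reduction, either of which would put the hydroxyl cis to H4a and misdirect the syn-elimination.
Fallback (sets out from 16, returns at 19): the reduction is run under the conditions that give the other epimer most cleanly, and the 4α-carbinol epimer of 17 F7 is isolated. Its axial C4–O bond is antiperiplanar to the axial H3 and to no other hydrogen (H4a is equatorial), so an anti-elimination with POCl3 in pyridine converts it into the same alkene 19. Both epimers can therefore be used, each with its matching elimination.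

**Step 9.** The most likely failure is ionisation of the hindered secondary sulfamate instead of the cyclic elimination, with hydride shift or capture by the enol ether, or simple return of starting alcohol.
Fallback (sets out from 16, returns at 19; it also bypasses step 8): the carbinol is avoided. Kinetic enolisation of 16 with KN(SiMe3)2 at −78 °C removes the axial H3, which is aligned with the carbonyl π system while H4a is equatorial, and trapping with PhNTf2 gives the C3=C4 enol trifluoromethanesulfonate of 16 F8. Reduction of the C–O bond with Pd(OAc)2, PPh3, HCO2H and Et3N gives 19.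

**Step 14.** The most likely failure is incomplete sulfation of the crowded C7 hydroxyl (flanked by the C8 methyl group and facing C1), followed by loss of the amphiphilic salt on isolation.
Fallback (sets out from 25, returns at 27): the sulfate is introduced in neutral, protected form. Alcohol 25 with 2,2,2-trichloroethyl chlorosulfate, Et3N and DMAP gives the 2,2,2-trichloroethyl sulfate diester of 25 F9, which can be purified on silica. Zn and HCO2NH4 in MeOH remove the trichloroethyl group, and NaHCO3 exchange gives 27.

## Further compounds

F1 | step 7 | {[(4R)-4-{[(tert-butyldimethylsilyl)oxy]methyl}cyclohex-1-en-1-yl]oxy}trimethylsilane | C[Si](C)(C)OC1=CC[C@H](CO[Si](C)(C)C(C)(C)C)CC1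
F2 | step 7 | (4R)-4-{[(tert-butyldimethylsilyl)oxy]methyl}cyclohex-2-en-1-one | O=C1C=C[C@H](CO[Si](C)(C)C(C)(C)C)CC1
F3 | step 7 | cis-fused adduct without C2 and C3 substituents: C4 ketone, C6=C7 TBS enol ether, 1α-CH2OTBS, 8β-methyl, H4a and H8a α | C1CC(=O)[C@H]2CC=C(O[Si](C)(C)C(C)(C)C)[C@@H](C)[C@H]2[C@@H]1CO[Si](C)(C)C(C)(C)C
F4 | step 7 | C2=C3 enone of F3 | C1=CC(=O)[C@H]2CC=C(O[Si](C)(C)C(C)(C)C)[C@@H](C)[C@H]2[C@@H]1CO[Si](C)(C)C(C)(C)C
F5 | step 4 | (4S)-4-{[(tert-butyldimethylsilyl)oxy]methyl}-2-iodocyclohex-2-en-1-one | O=C1C(I)=C[C@@H](CO[Si](C)(C)C(C)(C)C)CC1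
F6 | step 4 | (4S)-4-{[(tert-butyldimethylsilyl)oxy]methyl}-2-methylcyclohex-2-en-1-one | O=C1C(C)=C[C@@H](CO[Si](C)(C)C(C)(C)C)CC1
F7 | step 8 | 4α-carbinol epimer of 17 | C/C=C(\C)[C@H]1[C@H](C)[C@H](O)[C@H]2CC=C(O[Si](C)(C)C(C)(C)C)[C@@H](C)[C@H]2[C@@H]1CO[Si](C)(C)C(C)(C)C
F8 | step 9 | C3=C4 enol trifluoromethanesulfonate of 16 | C/C=C(\C)[C@H]1C(C)=C(OS(=O)(=O)C(F)(F)F)[C@H]2CC=C(O[Si](C)(C)C(C)(C)C)[C@@H](C)[C@H]2[C@@H]1CO[Si](C)(C)C(C)(C)C
F9 | step 14 | 2,2,2-trichloroethyl sulfate diester of 25 | C/C=C(\C)[C@H]1C(C)=C[C@H]2CC[C@@H](OS(=O)(=O)OCC(Cl)(Cl)Cl)[C@@H](C)[C@H]2[C@@H]1/C=C/C=C/C(=O)OCC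
A1 | alternative 1 | bicyclo[2.2.2]octenol: bridgeheads C3 (methyl) and C8a; bridges C4=C4a, C1(CH2OTBS)–C2(butenyl) and C7(OH)(vinyl)–C8(methyl); vinyl on the side of the alkene bridge | C/C=C(\C)[C@@H]1[C@@H](CO[Si](C)(C)C(C)(C)C)[C@H]2C=C[C@]1(C)[C@](O)(C=C)[C@H]2C
A2 | alternative 1 | cis-fused C7 ketone with C3=C4 alkene and 1α-CH2OTBS (silyl ether of 20) | C/C=C(\C)[C@H]1C(C)=C[C@H]2CCC(=O)[C@@H](C)[C@H]2[C@@H]1CO[Si](C)(C)C(C)(C)C
A3 | alternative 2 | keto aldehyde: 2-methylcyclohex-2-en-1-one bearing at C4 (decalin C4a) the chain (Z)-CH=C(Me)–CH[(E)-but-2-en-2-yl]–CH2–CHO | C/C=C(\C)[C@H](CC=O)/C(C)=C\[C@H]1CCC(=O)C(C)=C1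
A4 | alternative 2 | cis-fused keto aldehyde: C7 ketone, 1α-formyl, C3=C4 alkene | C/C=C(\C)[C@H]1C(C)=C[C@H]2CCC(=O)[C@@H](C)[C@H]2[C@@H]1C=O
A5 | alternative 3 | (Z)-alkenyl iodide: cyclohexene ring B (C4a=C5, 7β-OTBS, 8β-methyl) with C8a bearing CH(CO2Me)–CH[(E)-but-2-en-2-yl]–C(Me)=CHI | C/C=C(\C)[C@@H](/C(C)=C\I)[C@@H](C(=O)OC)[C@H]1C=CC[C@@H](O[Si](C)(C)C(C)(C)C)[C@H]1C
A6 | alternative 3 | cis-fused diene ester: C3=C4 and C5=C6 alkenes, 1α-CO2Me, 7β-OTBS, 8β-methyl | C/C=C(\C)[C@H]1C(C)=C[C@H]2C=C[C@@H](O[Si](C)(C)C(C)(C)C)[C@@H](C)[C@H]2[C@@H]1C(=O)OC
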